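## Analysis of the target

Compound 27 is a labdane (labdane numbering throughout) with a trans-fused decalin: ring A is C1–C5 with C10 and carries the gem-dimethyl group on C4, ring B is C5–C10. Its tetrasubstituted C8=C9 bond carries the C8 methyl group and, on C9, the chain C11–C16 that ends in an (E)-3-methylpent-2-enoic acid. The four stereocentres C5, C6, C7 and C10 are all S: H-5 is α and the C10 methyl β, the C6 acetate is β and axial, syn to the axial methyls on C4 and C10, and the C7 3-methylbutanoate is α and pseudoaxial, so the two ester oxygens are trans-diaxial. C10 is the one centre that cannot be corrected later, so it fixes the absolute configuration, and C5, C6 and C7 must be set relative to it. The C7 ester is allylic to C8=C9, and two different esters beside a free acid rule out any hydrolysis at the end, so the acid must be freed under neutral conditions and C13=C14 must be made E. The hard points are the quaternary C10 next to the quaternary C4, the fully substituted ring alkene, and two differently acylated oxygens in the diaxial array, one of them on the strongly shielded C6. The strategy rests on C6, a single oxygenated carbon between C5 and C7 with C8=C9 β,γ to it: this is the pattern formed when CO is inserted into a C5–C9–C10 cyclopropane whose C9 bears an isopropenyl group (the future C7, C8 and C8 methyl). The resulting C6 ketone then brings in O7 through its enolate and O6 by reduction.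

## Retrosynthetic reasoning

**27 ⇒ 26.** The acid is unmasked last by cutting the O–allyl bond of 26. An allyl ester is the one carboxyl protecting group that can be removed without acid, base or hydride in the presence of the acetate and the allylic 3-methylbutanoate.

**26 ⇒ 25 ⇒ 24.** The acetyl C–O bond is cut, then the C6–H bond: 25 comes from ketone 24 by hydride addition. The ketone is the natural precursor because the β face of C6 is blocked by two syn-axial methyl groups, so reduction can only give the axial 6β-alcohol. Acylating O7 before the reduction differentiates the two oxygens without any protecting group; they end trans-diaxial, a geometry in which acyl migration is not possible.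

**24 ⇒ 22 ⇒ 20.** The acyl group comes from anhydride 23. The C7–O bond is cut back to the sodium dienolate 21 of the β,γ-unsaturated ketone 20. C7 is both α to the carbonyl and allylic, so it is the kinetic site of deprotonation, and an electrophilic oxygen source enters there. The α face is both the pseudoaxial direction and the side away from the axial methyls, but only in the trans-fused series. C5 must therefore be correct before this step.

**20 ⇒ 18 ⇒ 17.** No skeletal bond is cut here; these two steps correct C5. The ring expansion forms C5–C6 with retention, so its product 17 is cis-fused. H-5 can only be equilibrated through the enol(ate), and the C7 hydrogens of 17 are far more acidic than H-5. Thermodynamic treatment therefore necessarily moves the double bond into conjugation, giving 18. The 8-ene is restored by forming the linear potassium dienolate 19 under equilibrating conditions and protonating it kinetically at C7.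

**Consequence for C9.** Because these steps run through a dienolate whose terminus is C9, C9 must not carry a CH2–O group. A C11 oxygen would be expelled by 1,6-elimination, and a C11 halide could not coexist with the ketone at all. The complete side chain is therefore placed on C9 before ring B is made. This also removes all chain-building steps from the stage where the sensitive diester exists.

**17 ⇒ 15 + 16 (key disconnection).** C5–C6 and C6–C7 are cut and C6 is removed as carbon monoxide 16. What remains is vinylcyclopropane 15: cyclopropane C5–C9–C10, isopropenyl group on C9. This cut takes ring B apart at the one carbon that carries no carbon substituent. It leaves C10, set earlier, untouched. The forward step must open C5–C9 and not C9–C10.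

**15 ⇒ 13 + 14; 13 ⇒ 12 ⇒ 10 + 11; 10 ⇒ 9 ⇒ 8.** C13=C14 is cut by olefination of methyl ketone 13 with phosphonoacetate 14. C11=C12 of enone 12 is cut by olefination of aldehyde 10 with ketophosphonate 11, followed forward by conjugate reduction. C11 is traced back through alcohol 9 to the ester carbon of 8. All of this is done on a robust hydrocarbon-like intermediate, where the E/Z isomers can be separated early.

**8 ⇒ 7 ⇒ 4 + 6.** The C8=C7 methylene comes from the acetyl group of 7. The two cyclopropane bonds C9–C5 and C9–C10 are cut to alkene 4 and the diazo keto ester 6. This one step builds the quaternary C9 with both of its future substituents and sets C10.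

**4 ⇒ 2 ⇒ 1; 6 ⇒ 5.** The trisubstituted alkene 4 is traced regiospecifically to ketone 1 through sulfonylhydrazone 2. The diazo ester 6 comes from methyl acetoacetate 5.

## Alternatives that were turned down

Alternative 1: intramolecular Diels–Alder reaction.
- Disconnection: C5–C10 and C6–C7 are cut together, so both rings come from the open-chain trienal A2.
- Forward step: a chiral oxazaborolidinium Lewis acid activates the (E)-enal (C5=C6, formyl on C6), which adds across the 7,9-diene already carrying the C7 ester. The product is the bicyclic aldehyde A1.
- For: one step forms two rings and two C–C bonds and sets C5, C6, C7 and C10 under catalyst control, with the trans fusion obtained directly. On these points it is stronger than the chosen route, which needs three steps after the ring expansion to correct C5 and bring in O7.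
- Against: the bond C5–C10 joins a neopentyl dienophile carbon to a fully substituted diene terminus. One substituent on C10 must point inward, which disfavours the s-cis diene. The 1-acyloxy diene is exposed to a strong Lewis acid. A2 needs a stereodefined tetrasubstituted C9=C10 and a trisubstituted enol ester C7=C8.
- After the key step: the formyl group of A1 is α while the acetate of 27 is β. A Baeyer–Villiger reaction would retain configuration, so the carbon must be removed through the C6 ketone, which is compound 24 of the present route.
- Comparison: if the cycloaddition worked it would reach 24 in fewer steps. The chosen strategy offers instead a precursor made from a simple ketone, with no stereodefined tetrasubstituted diene, and a key step whose regiochemistry follows from the substitution pattern.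

Alternative 2: dearomative para-alkylation.
- Disconnection: C1–C10 is cut, so ring A is closed onto an aromatic ring B.
- Forward step: the phenolate of bromide A4, ion-paired with a chiral quaternary ammonium cation, is alkylated at its para carbon C10. This gives the cross-conjugated dienone A3 with the quaternary centre in place.
- For: cheap aromatic starting materials, and C10 set in a single catalytic step on a flat substrate. On the origin of the absolute configuration it is at least as strong as the chosen route, whose asymmetric cyclopropanation is one of its uncertain steps.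
- Against: A3 has the wrong substitution and oxidation pattern. C9 bears hydrogen and still needs the side chain, by conjugate addition and re-oxidation to restore C8=C9. The carbonyl is on C7 and a chlorine on C6. C5=C6 must be reduced to the trans fusion. C5, C6 and C7 each need a step of their own.
- Comparison: the sequence after the key step is clearly longer. The chosen strategy delivers ring B with the C8 methyl, the C9 chain, C8=C9 and the C6 carbonyl in place.

Alternative 3: final ring closure by olefin metathesis.
- Disconnection: C8=C9 is cut; ring B is closed last from diene A6.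
- Forward step: a ruthenium alkylidene with an unhindered N-heterocyclic carbene ligand joins the isopropenyl carbon C8 to the methylene-bearing C9, giving the trichloroethyl ester A5.
- For: all four stereocentres and both esters are in place before ring closure and only one deprotection follows. The end-game is shorter than the chosen one and has no epimerisable ketone stage.
- Against: a tetrasubstituted alkene must be formed from two 1,1-disubstituted alkenes, one on the quaternary C10 and the other beside the C7 ester, which is at the limit of the method. The C5–C6–C7 triad of A6 must be built without a ring B to control it. The riskiest C–C bond formation comes at the very end, on the most valuable material.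
- Comparison: the chosen strategy places its risk in the middle of the route, and uses the rigid ring B to set C6 and C7.

Key step: step 11

Remark on the chemistry: the cyclopropane intermediates 7–15 are drawn with the acetyl or isopropenyl group exo (anti to C1 and C4); any C9 epimer formed in step 4 would be carried along, since C9 becomes trigonal in step 11.

## Route

Step 1
Reactants: 1 2,2,6-trimethylcyclohexanone
Product: 2 2,2,6-trimethylcyclohexanone 2,4,6-triisopropylbenzenesulfonylhydrazone
Conditions: 2,4,6-triisopropylbenzenesulfonohydrazide, cat. HCl, MeCN, 23 °C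
Reagents that add atoms: 2,4,6-triisopropylbenzenesulfonohydrazide, CC(C)c1cc(C(C)C)c(S(=O)(=O)NN)c(C(C)C)c1
Why: Acid-catalysed hydrazone formation; the hindered arylsulfonyl group later prevents ortho-metalation, and the ketone stereocentre is irrelevant because that carbon becomes trigonal in step 2.

Step 2
Reactants: 2 2,2,6-trimethylcyclohexanone 2,4,6-triisopropylbenzenesulfonylhydrazone
Product: 4 1,3,3-trimethylcyclohex-1-ene, via 2,6,6-trimethylcyclohex-1-enyllithium 3 (not isolated)
Conditions: n-BuLi (2.2 equiv), TMEDA, hexane–THF, −78 to 0 °C; then H2O
Reagents that add atoms: none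
Why: Shapiro reaction: the hydrazone dianion forms at the only α-carbon that bears hydrogen and loses sulfinate and dinitrogen to give vinyllithium 3; protonation places the double bond regiospecifically between the former carbonyl carbon and the methyl-bearing carbon.

Step 3
Reactants: 5 methyl acetoacetate
Product: 6 methyl 2-diazo-3-oxobutanoate
Conditions: 4-acetamidobenzenesulfonyl azide, Et3N, MeCN, 0 to 23 °C
Reagents that add atoms: 4-acetamidobenzenesulfonyl azide, CC(=O)Nc1ccc(cc1)S(=O)(=O)N=[N+]=[N-]
Why: Regitz diazo transfer to the active methylene group of the β-keto ester.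

Step 4
Reactants: 4 1,3,3-trimethylcyclohex-1-ene (2 equiv); 6 methyl 2-diazo-3-oxobutanoate
Product: 7 methyl (1S,6R,7R)-7-acetyl-1,5,5-trimethylbicyclo[4.1.0]heptane-7-carboxylate (acetyl exo)
Conditions: Rh2(TCPTTL)4 (dirhodium tetrakis[N-tetrachlorophthaloyl-tert-leucinate], 1 mol%; one antipode, selected for the 10S series), CH2Cl2, 23 °C, 6 added over 8 h
Reagents that add atoms: none
Why: Cyclopropanation by the electrophilic rhodium carbenoid of 6: the carbenoid carbon (C9) bonds first to the less substituted alkene carbon (C5) and closes onto C10 on the same face, so the fusion is necessarily cis. The chiral carboxylate ligands are relied on to select the alkene face that gives the 10S series; the ketone, the trans-directing group of keto ester carbenoids, is expected anti to ring A.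

Step 5
Reactants: 7 methyl (1S,6R,7R)-7-acetyl-1,5,5-trimethylbicyclo[4.1.0]heptane-7-carboxylate
Product: 8 methyl (1S,6R,7S)-1,5,5-trimethyl-7-(prop-1-en-2-yl)bicyclo[4.1.0]heptane-7-carboxylate
Conditions: Ph3PCH3Br, KOtBu, THF, 0 to 50 °C
Reagents that add atoms: methyltriphenylphosphonium bromide, C[P+](c1ccccc1)(c1ccccc1)c1ccccc1.[Br-]
Why: Wittig methylenation; the non-stabilised ylide attacks the ketone and leaves the hindered quaternary ester untouched, and no stereocentre is affected.

Step 6
Reactants: 8 methyl (1S,6R,7S)-1,5,5-trimethyl-7-(prop-1-en-2-yl)bicyclo[4.1.0]heptane-7-carboxylate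
Product: 9 [(1S,6R,7S)-1,5,5-trimethyl-7-(prop-1-en-2-yl)bicyclo[4.1.0]heptan-7-yl]methanol
Conditions: LiAlH4, Et2O, 0 °C
Reagents that add atoms: none
Why: Hydride reduction of the ester to the primary alcohol (C11); the isolated alkene and the cyclopropane are inert.

Step 7
Reactants: 9 [(1S,6R,7S)-1,5,5-trimethyl-7-(prop-1-en-2-yl)bicyclo[4.1.0]heptan-7-yl]methanol
Product: 10 (1S,6R,7S)-1,5,5-trimethyl-7-(prop-1-en-2-yl)bicyclo[4.1.0]heptane-7-carbaldehyde
Conditions: Dess–Martin periodinane, NaHCO3, CH2Cl2, 0 to 23 °C
Reagents that add atoms: none
Why: Dess–Martin oxidation under buffered conditions; the aldehyde has no α-hydrogen and cannot enolise or epimerise.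

Step 8
Reactants: 10 (1S,6R,7S)-1,5,5-trimethyl-7-(prop-1-en-2-yl)bicyclo[4.1.0]heptane-7-carbaldehyde; 11 dimethyl (2-oxopropyl)phosphonate
Product: 12 (E)-4-[(1S,6R,7R)-1,5,5-trimethyl-7-(prop-1-en-2-yl)bicyclo[4.1.0]heptan-7-yl]but-3-en-2-one
Conditions: NaH, THF, 0 to 23 °C
Reagents that add atoms: none
Why: Horner–Wadsworth–Emmons olefination; the keto phosphonate anion adds even to the neopentyl aldehyde and the stabilised reagent gives the (E)-enone, forming C11=C12.

Step 9
Reactants: 12 (E)-4-[(1S,6R,7R)-1,5,5-trimethyl-7-(prop-1-en-2-yl)bicyclo[4.1.0]heptan-7-yl]but-3-en-2-one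
Product: 13 4-[(1S,6R,7R)-1,5,5-trimethyl-7-(prop-1-en-2-yl)bicyclo[4.1.0]heptan-7-yl]butan-2-one
Conditions: [(Ph3P)CuH]6 (0.25 equiv), H2O (3 equiv), THF, 23 °C
Reagents that add atoms: none
Why: Copper hydride conjugate reduction: hydride goes to the β-carbon C11 and water protonates the copper enolate. The unactivated isopropenyl group and the cyclopropane are not touched, which hydrogenation could not guarantee.

Step 10
Reactants: 13 4-[(1S,6R,7R)-1,5,5-trimethyl-7-(prop-1-en-2-yl)bicyclo[4.1.0]heptan-7-yl]butan-2-one; 14 allyl diethylphosphonoacetate
Product: 15 allyl (E)-3-methyl-5-[(1S,6R,7R)-1,5,5-trimethyl-7-(prop-1-en-2-yl)bicyclo[4.1.0]heptan-7-yl]pent-2-enoate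
Conditions: NaH, THF, 0 to 50 °C; Z isomer removed by chromatography
Reagents that add atoms: none
Why: Horner–Wadsworth–Emmons olefination of the methyl ketone; the (E)-ester, with the chain trans to the ester group, is the favoured isomer and should predominate. The isomers are separated here, early and on a robust compound.

Step 11
Reactants: 15 allyl (E)-3-methyl-5-[(1S,6R,7R)-1,5,5-trimethyl-7-(prop-1-en-2-yl)bicyclo[4.1.0]heptan-7-yl]pent-2-enoate; 16 carbon monoxide
Product: 17 allyl (13E)-6-oxo-5β-labda-8,13-dien-15-oate (cis-fused: 5β-H, 10β-methyl; 5R,10S)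
Conditions: [Rh(CO)2Cl]2 (5 mol%), CO (1 atm), toluene, 90 °C
Reagents that add atoms: none
Why: Monovalent rhodium binds the exo isopropenyl group and adds oxidatively into the adjacent C5–C9 cyclopropane bond, giving a σ-alkyl (C5) η3-allyl (C9–C8–C7) rhodacycle; CO inserts into the Rh–C5 bond and reductive elimination between the acyl carbon C6 and the unsubstituted allyl terminus C7 releases the cyclohex-3-enone. The closest known reaction type is the rhodium- or iron-carbonyl-mediated carbonylative [5+1] ring expansion of vinylcyclopropanes to β,γ-unsaturated cyclohexenones. Ring B is closed as a formal [5+1] annulation, completed in the reductive elimination that forms C6–C7; closure at the other allyl terminus C9 would give a cyclobutanone and is not expected. The one stereocentre that is re-formed, C5, keeps the configuration of the cis-fused cyclopropane because oxidative addition and migratory insertion both go with retention, so H-5 stays cis to the C10 methyl and the product is the cis-fused ketone; C10 is not touched. The step needs cleavage of C5–C9 and not of C9–C10: C5 is secondary while C10 is quaternary, and on the exo face, where the alkene holds the metal, C5 carries only hydrogen while C10 carries a methyl group. β-Hydride elimination from the C5–Rh alkyl, the usual escape of such metallacycles, is excluded because both neighbours of C5 (C4 and C10) are quaternary. The unsaturated ester of the side chain is remote and electron-poor and should not compete for the metal.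

Step 12
Reactants: 17 allyl (13E)-6-oxo-5β-labda-8,13-dien-15-oate
Product: 18 allyl (13E)-6-oxolabda-7,13-dien-15-oate (5α-H, 9α-H, 10β-methyl; 5S,9S,10R)
Conditions: K2CO3, allyl alcohol, 45 °C
Reagents that add atoms: none
Why: Base-mediated equilibration through the enolates of the ketone: the acidic C7 hydrogens exchange first and the double bond moves into conjugation, H-5 then epimerises to the more stable trans-fused ketone, and C9 is protonated axially from the α face so that the chain is equatorial. Allyl alcohol as solvent makes transesterification of the allyl ester degenerate, and nothing that could be eliminated sits on C11.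

Step 13
Reactants: 18 allyl (13E)-6-oxolabda-7,13-dien-15-oate
Product: 20 allyl (13E)-6-oxolabda-8,13-dien-15-oate (5α-H; 10β-methyl; 5S,10S), via potassium dienolate 19 (not isolated)
Conditions: KOtBu (1.1 equiv), THF, 0 °C; then AcOH, −78 °C
Reagents that add atoms: none
Why: Deconjugation by kinetic protonation: tert-butoxide removes a γ-hydrogen and, with the liberated tert-butanol as proton shuttle, the most stable linear dienolate 19 (tetrasubstituted C8=C9) is formed. A dienolate is protonated fastest at its α-carbon C7, which returns the β,γ-unsaturated ketone without touching C5.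

Step 14
Reactants: 20 allyl (13E)-6-oxolabda-8,13-dien-15-oate
Product: 22 allyl (13E)-7α-hydroxy-6-oxolabda-8,13-dien-15-oate (5S,7S,10S), via sodium dienolate 21 (not isolated)
Conditions: NaN(SiMe3)2 (1.1 equiv), THF, −78 °C; 2-(phenylsulfonyl)-3-phenyloxaziridine, −78 °C; AcOH
Reagents that add atoms: 2-(phenylsulfonyl)-3-phenyloxaziridine, O=S(=O)(c1ccccc1)N1OC1c1ccccc1
Why: Davis oxidation: the hindered amide base removes a proton kinetically from the doubly activated C7 rather than from the tertiary C5, giving the sodium dienolate 21 under aprotic conditions, and a sodium enolate is the usual partner of the sulfonyloxaziridine, which hydroxylates it at the α-carbon. Attack on the α face is the pseudoaxial direction on the ring B half-chair and lies opposite to the axial methyls on C10 and C4, so the 7α-alcohol should result.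

Step 15
Reactants: 22 allyl (13E)-7α-hydroxy-6-oxolabda-8,13-dien-15-oate; 23 isovaleric anhydride
Product: 24 allyl (13E)-7α-(3-methylbutanoyloxy)-6-oxolabda-8,13-dien-15-oate
Conditions: DMAP (cat.), pyridine, CH2Cl2, 0 to 23 °C
Reagents that add atoms: none
Why: DMAP-catalysed acylation of the secondary alcohol under mild base, so that the α-ketol neither epimerises nor isomerises.

Step 16
Reactants: 24 allyl (13E)-7α-(3-methylbutanoyloxy)-6-oxolabda-8,13-dien-15-oate
Product: 25 allyl (13E)-6β-hydroxy-7α-(3-methylbutanoyloxy)labda-8,13-dien-15-oate (5S,6S,7S,10S)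
Conditions: NaBH4, CeCl3·7H2O, MeOH–THF, −40 °C
Reagents that add atoms: none
Why: Luche reduction: the β face of C6 is shielded by the syn-axial methyls on C4 and C10, so hydride adds from the α face and gives the axial 6β-alcohol. The trans-diaxial relation of O6 and O7 prevents acyl migration, and the conjugated ester is not reduced.

Step 17
Reactants: 25 allyl (13E)-6β-hydroxy-7α-(3-methylbutanoyloxy)labda-8,13-dien-15-oate
Product: 26 allyl (13E)-6β-acetoxy-7α-(3-methylbutanoyloxy)labda-8,13-dien-15-oate
Conditions: Ac2O, DMAP, Et3N, CH2Cl2, 40 °C
Reagents that add atoms: acetic anhydride, CC(=O)OC(C)=O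
Why: Acylation of the hindered axial alcohol with the small acetyl group under nucleophilic catalysis at slightly raised temperature; no stereocentre is affected.

Step 18
Reactants: 26 allyl (13E)-6β-acetoxy-7α-(3-methylbutanoyloxy)labda-8,13-dien-15-oate
Product: 27 (13E)-6β-acetoxy-7α-(3-methylbutanoyloxy)labda-8,13-dien-15-oic acid (5S,6S,7S,10S), the target
Conditions: Pd(PPh3)4 (5 mol%), morpholine, THF, 23 °C
Reagents that add atoms: none
Why: Tsuji–Trost deallylation: zerovalent palladium ionises the primary allyl ester and morpholine takes up the allyl group, under neutral conditions that leave the acetate, the 3-methylbutanoate and the hindered secondary allylic C7–O bond intact.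

## Compound list

1 | 2,2,6-trimethylcyclohexanone (racemic) | CC1CCCC(C)(C)C1=O | starting material
2 | 2,2,6-trimethylcyclohexanone 2,4,6-triisopropylbenzenesulfonylhydrazone | CC1CCCC(C)(C)C1=NNS(=O)(=O)c1c(C(C)C)cc(C(C)C)cc1C(C)C | intermediate
3 | 2,6,6-trimethylcyclohex-1-enyllithium | [Li]C1=C(C)CCCC1(C)C | intermediate (not isolated)
4 | 1,3,3-trimethylcyclohex-1-ene | CC1=CC(C)(C)CCC1 | intermediate
5 | methyl acetoacetate | CC(=O)CC(=O)OC | starting material
6 | methyl 2-diazo-3-oxobutanoate | CC(=O)C(=[N+]=[N-])C(=O)OC | intermediate
7 | methyl (1S,6R,7R)-7-acetyl-1,5,5-trimethylbicyclo[4.1.0]heptane-7-carboxylate | CC(=O)[C@@]1(C(=O)OC)[C@@H]2C(C)(C)CCC[C@]12C | intermediate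
8 | methyl (1S,6R,7S)-1,5,5-trimethyl-7-(prop-1-en-2-yl)bicyclo[4.1.0]heptane-7-carboxylate | C=C(C)[C@@]1(C(=O)OC)[C@@H]2C(C)(C)CCC[C@]12C | intermediate
9 | [(1S,6R,7S)-1,5,5-trimethyl-7-(prop-1-en-2-yl)bicyclo[4.1.0]heptan-7-yl]methanol | C=C(C)[C@@]1(CO)[C@@H]2C(C)(C)CCC[C@]12C | intermediate
10 | (1S,6R,7S)-1,5,5-trimethyl-7-(prop-1-en-2-yl)bicyclo[4.1.0]heptane-7-carbaldehyde | C=C(C)[C@@]1(C=O)[C@@H]2C(C)(C)CCC[C@]12C | intermediate
11 | dimethyl (2-oxopropyl)phosphonate | COP(=O)(CC(C)=O)OC | starting material
12 | (E)-4-[(1S,6R,7R)-1,5,5-trimethyl-7-(prop-1-en-2-yl)bicyclo[4.1.0]heptan-7-yl]but-3-en-2-one | C=C(C)[C@@]1(/C=C/C(C)=O)[C@@H]2C(C)(C)CCC[C@]12C | intermediate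
13 | 4-[(1S,6R,7R)-1,5,5-trimethyl-7-(prop-1-en-2-yl)bicyclo[4.1.0]heptan-7-yl]butan-2-one | C=C(C)[C@@]1(CCC(C)=O)[C@@H]2C(C)(C)CCC[C@]12C | intermediate
14 | allyl diethylphosphonoacetate | CCOP(=O)(CC(=O)OCC=C)OCC | starting material
15 | allyl (E)-3-methyl-5-[(1S,6R,7R)-1,5,5-trimethyl-7-(prop-1-en-2-yl)bicyclo[4.1.0]heptan-7-yl]pent-2-enoate | C=C(C)[C@@]1(CC/C(C)=C/C(=O)OCC=C)[C@@H]2C(C)(C)CCC[C@]12C | intermediate
16 | carbon monoxide | [C-]#[O+] | starting material
17 | allyl (13E)-6-oxo-5β-labda-8,13-dien-15-oate (cis-fused) | O=C1CC(C)=C(CC/C(C)=C/C(=O)OCC=C)[C@@]2(C)CCCC(C)(C)[C@@H]12 | intermediate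
18 | allyl (13E)-6-oxolabda-7,13-dien-15-oate (5α-H, 9α-H) | O=C1C=C(C)[C@H](CC/C(C)=C/C(=O)OCC=C)[C@@]2(C)CCCC(C)(C)[C@H]12 | intermediate
19 | potassium dienolate of 20 (C6=C7, C8=C9) | [K+].[O-]C1=CC(C)=C(CC/C(C)=C/C(=O)OCC=C)[C@@]2(C)CCCC(C)(C)[C@H]12 | intermediate (not isolated)
20 | allyl (13E)-6-oxolabda-8,13-dien-15-oate (5α-H) | O=C1CC(C)=C(CC/C(C)=C/C(=O)OCC=C)[C@@]2(C)CCCC(C)(C)[C@H]12 | intermediate
21 | sodium dienolate of 20 (C6=C7, C8=C9) | [Na+].[O-]C1=CC(C)=C(CC/C(C)=C/C(=O)OCC=C)[C@@]2(C)CCCC(C)(C)[C@H]12 | intermediate (not isolated)
22 | allyl (13E)-7α-hydroxy-6-oxolabda-8,13-dien-15-oate | O=C1[C@@H](O)C(C)=C(CC/C(C)=C/C(=O)OCC=C)[C@@]2(C)CCCC(C)(C)[C@H]12 | intermediate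
23 | isovaleric anhydride | CC(C)CC(=O)OC(=O)CC(C)C | starting material
24 | allyl (13E)-7α-(3-methylbutanoyloxy)-6-oxolabda-8,13-dien-15-oate | O=C1[C@@H](OC(=O)CC(C)C)C(C)=C(CC/C(C)=C/C(=O)OCC=C)[C@@]2(C)CCCC(C)(C)[C@H]12 | intermediate
25 | allyl (13E)-6β-hydroxy-7α-(3-methylbutanoyloxy)labda-8,13-dien-15-oate | O[C@@H]1[C@@H](OC(=O)CC(C)C)C(C)=C(CC/C(C)=C/C(=O)OCC=C)[C@@]2(C)CCCC(C)(C)[C@H]12 | intermediate
26 | allyl (13E)-6β-acetoxy-7α-(3-methylbutanoyloxy)labda-8,13-dien-15-oate | CC(=O)O[C@@H]1[C@@H](OC(=O)CC(C)C)C(C)=C(CC/C(C)=C/C(=O)OCC=C)[C@@]2(C)CCCC(C)(C)[C@H]12 | intermediate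
27 | (13E)-6β-acetoxy-7α-(3-methylbutanoyloxy)labda-8,13-dien-15-oic acid | CC(=O)O[C@@H]1[C@@H](OC(=O)CC(C)C)C(C)=C(CC/C(C)=C/C(=O)O)[C@@]2(C)CCCC(C)(C)[C@H]12 | target

## Step count and least certain steps

Total step count: 18. Longest linear sequence: 17 steps (1, 2, 4–18); step 3 prepares the diazo ester 6.

**Step 11 (key step).**
- What may go wrong: the metal may fail to insert into the congested C5–C9 bond between two quaternary neighbours, or may open C9–C10 instead. The rhodacycle may also lose hydrogen from C11 through its σ-allyl form and release a ring-opened diene before CO is taken up.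
- Fallback: the ring expansion is run with stoichiometric iron carbonyl under photochemical activation (Fe(CO)5, CO, hν, then gentle warming). A σ-alkyl π-allyl acyl iron carbonyl is formed near room temperature and demetallated thermally, so the thermal rhodium pathway that allows hydride loss is avoided. It sets out from 15 and comes back at 17 (or at its conjugated isomer, which step 12 accepts equally). It makes no new isolable compound.

**Step 4.**
- What may go wrong: poor discrimination of the two alkene faces, which differ only in the position of a methyl group and a hydrogen, so that the enantiomeric purity is low; allylic C–H insertion may also lower the efficiency.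
- Fallback: classical resolution. It sets out from 9 of insufficient enantiomeric purity. Esterification with (S)-O-acetylmandelic acid (carbodiimide, cat. DMAP) gives the (S)-O-acetylmandelate of 9 F1 and the (S)-O-acetylmandelate of the enantiomer of 9 F2. These diastereomers are separated by chromatography or crystallisation. Saponification of F1 (LiOH, THF–H2O) comes back at 9.

**Step 12.**
- What may go wrong: incomplete epimerisation at C5. The trans-fused ketone is destabilised by the contact between the equatorial C4 methyl and the C6 carbonyl oxygen, so the equilibrium may retain cis-fused material.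
- Fallback: C5 is set by kinetic protonation instead of equilibration. It sets out from 17. The mixture obtained from 17, containing 18 and its C5 epimer allyl (13E)-6-oxo-5β-labda-7,13-dien-15-oate F3, is deprotonated at C5 with LiN(iPr)2 at −78 °C. The resulting cross-conjugated lithium dienolate (C5=C6, C7=C8) F4 is protonated with 2,6-di-tert-butylphenol from the α face, away from the C10 methyl. It comes back at 18.

**Step 14.**
- What may go wrong: attack on the β face, because the facial bias rests on two axial methyls that are not adjacent to C7; over-oxidation of the α-ketol is also possible.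
- Fallback: if the epimer allyl (13E)-7β-hydroxy-6-oxolabda-8,13-dien-15-oate F5 is the main product, it is used. Mitsunobu esterification with 3-methylbutanoic acid (PPh3, diisopropyl azodicarboxylate) inverts C7 at the activated allylic carbinol. It sets out from 20 and comes back at 24, replacing step 15.

**Step 10.**
- What may go wrong: insufficient E/Z selectivity in the olefination of the methyl ketone, with loss of material in the separation.
- Fallback: the trisubstituted alkene is made stereospecifically by cross-coupling. It sets out from 10. Wittig methylenation gives (1S,6R,7R)-7-ethenyl-1,5,5-trimethyl-7-(prop-1-en-2-yl)bicyclo[4.1.0]heptane F6. 9-BBN hydroborates the monosubstituted vinyl group in preference to the isopropenyl group and gives the B-alkyl-9-borabicyclo[3.3.1]nonane F7. This is coupled (PdCl2(dppf), K3PO4, DMF–THF) with allyl (E)-3-(trifluoromethylsulfonyloxy)but-2-enoate F8, made from allyl acetoacetate with Tf2O and aqueous Me4NOH. The coupling retains the alkene geometry, so it comes back at 15 and replaces steps 8–10.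

## Further compounds

F0 | step 11 | none | none
F1 | step 4 | (S)-O-acetylmandelate of 9 | C=C(C)[C@@]1(COC(=O)[C@@H](OC(C)=O)c2ccccc2)[C@@H]3C(C)(C)CCC[C@]13C
F2 | step 4 | (S)-O-acetylmandelate of the enantiomer of 9 | C=C(C)[C@]1(COC(=O)[C@@H](OC(C)=O)c2ccccc2)[C@H]3C(C)(C)CCC[C@@]13C
F3 | step 12 | allyl (13E)-6-oxo-5β-labda-7,13-dien-15-oate (5β-H, 9α-H) | O=C1C=C(C)[C@H](CC/C(C)=C/C(=O)OCC=C)[C@@]2(C)CCCC(C)(C)[C@@H]12
F4 | step 12 | lithium 5,7-dien-6-olate of 18 (cross-conjugated dienolate) | [Li+].[O-]C=1C=C(C)[C@H](CC/C(C)=C/C(=O)OCC=C)[C@@]2(C)CCCC(C)(C)C=12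
F5 | step 14 | allyl (13E)-7β-hydroxy-6-oxolabda-8,13-dien-15-oate | O=C1[C@H](O)C(C)=C(CC/C(C)=C/C(=O)OCC=C)[C@@]2(C)CCCC(C)(C)[C@H]12
F6 | step 10 | (1S,6R,7R)-7-ethenyl-1,5,5-trimethyl-7-(prop-1-en-2-yl)bicyclo[4.1.0]heptane | C=C(C)[C@@]1(C=C)[C@@H]2C(C)(C)CCC[C@]12C
F7 | step 10 | 9-{2-[(1S,6R,7R)-1,5,5-trimethyl-7-(prop-1-en-2-yl)bicyclo[4.1.0]heptan-7-yl]ethyl}-9-borabicyclo[3.3.1]nonane | C=C(C)[C@@]1(CCB2C3CCCC2CCC3)[C@@H]4C(C)(C)CCC[C@]14C
F8 | step 10 | allyl (E)-3-(trifluoromethylsulfonyloxy)but-2-enoate | C/C(OS(=O)(=O)C(F)(F)F)=C\C(=O)OCC=C
A1 | alternative 1 | allyl (13E)-6α-formyl-7α-(3-methylbutanoyloxy)labda-8,13-dien-15-oate (5α-H, 10β-methyl) | O=C[C@H]1[C@@H](OC(=O)CC(C)C)C(C)=C(CC/C(C)=C/C(=O)OCC=C)[C@@]2(C)CCCC(C)(C)[C@H]12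
A2 | alternative 1 | open-chain (5E,7E,9E)-trienal with the C7 3-methylbutanoate and the allyl ester side chain | O=C/C=C/C(C)(C)CCC/C(C)=C(\CC/C(C)=C/C(=O)OCC=C)/C(C)=C/OC(=O)CC(C)C
A3 | alternative 2 | 1-chloro-3,4a,8,8-tetramethyl-5,6,7,8-tetrahydronaphthalen-2(4aH)-one | O=C1C(Cl)=C2C(C)(C)CCC[C@]2(C)C=C1C
A4 | alternative 2 | 3-(5-bromo-2-methylpentan-2-yl)-2-chloro-4,6-dimethylphenol | Oc1c(Cl)c(C(C)(C)CCCBr)c(C)cc1C
A5 | alternative 3 | 2,2,2-trichloroethyl (13E)-6β-acetoxy-7α-(3-methylbutanoyloxy)labda-8,13-dien-15-oate | CC(=O)O[C@@H]1[C@@H](OC(=O)CC(C)C)C(C)=C(CC/C(C)=C/C(=O)OCC(Cl)(Cl)Cl)[C@@]2(C)CCCC(C)(C)[C@H]12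
A6 | alternative 3 | ring A diene with the C6 acetate, C7 3-methylbutanoate and C8 isopropenyl chain on C5 and the C9 1,1-disubstituted alkene on C10 | C=C(C)[C@H](OC(=O)CC(C)C)[C@@H](OC(C)=O)[C@H]1C(C)(C)CCC[C@]1(C)C(=C)CC/C(C)=C/C(=O)OCC(Cl)(Cl)Cl
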